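## Retrosynthetic overview

1. The last ring is the chain-bearing oxolane: the side-chain hydroxyl closes onto a 2-alkyl-5-methyl-4,5-dihydrofuran under a chiral Brønsted acid, which creates the spiro centre.
2. The C(sp3)–C(sp2) bond at the future spiro carbon comes from a palladium-catalysed Negishi coupling of a primary alkylzinc with the ketene acetal phosphate of (R)-γ-valerolactone; the methyl-bearing ring arrives preformed.
3. The first ring made is the phthalide lactone: carboxylate-directed ortho C–H addition of 2,4-dimethoxybenzoic acid to an aliphatic aldehyde, then lactonization, sets C3.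
4. The aldehyde comes from hept-6-enyl Grignard and (S)-2-(2-bromoethyl)oxirane (chiral-pool carbinol), silylation and ozonolysis; the acid comes from resorcinol by Kolbe–Schmitt carboxylation, methylation and saponification.
5. Ring order: benzene ring (bought) → phthalide lactone (step 8) → dihydrofuran attached (step 9) → spiro ring closure (step 11).

Assumption: (S)-2-(2-bromoethyl)oxirane and (R)-γ-valerolactone are bought enantiopure, and the antipode of each chiral catalyst (steps 8 and 11) that gives the stated configuration is fixed by one screening run.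

## Route

Step 1
Reactants: 1 resorcinol
Product: 2 2,4-dihydroxybenzoic acid
Conditions: KHCO3 (5 equiv), H2O, CO2 atmosphere, 100 °C; then conc. HCl
Reagents that add atoms: potassium hydrogen carbonate, [K+].OC([O-])=O
Why: Kolbe–Schmitt carboxylation puts the carboxyl group ortho to one hydroxyl and para to the other on the electron-rich ring, which is the position of the later lactone carbonyl; no stereocentre.

Step 2
Reactants: 2 2,4-dihydroxybenzoic acid
Product: 3 methyl 2,4-dimethoxybenzoate
Conditions: Me2SO4 (4 equiv), K2CO3 (6 equiv), acetone, reflux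
Reagents that add atoms: dimethyl sulfate, COS(=O)(=O)OC
Why: Exhaustive Williamson-type O-methylation of both phenols and the carboxylate, with excess reagent and reflux to overcome the hydrogen-bonded ortho phenol.

Step 3
Reactants: 3 methyl 2,4-dimethoxybenzoate
Product: 4 2,4-dimethoxybenzoic acid
Conditions: LiOH·H2O, THF/MeOH/H2O, 50 °C; then 1 M HCl
Reagents that add atoms: lithium hydroxide, [Li+].[OH-]
Why: Saponification by acyl–oxygen cleavage frees the carboxylic acid that later directs the C–H activation and leaves the aryl methyl ethers untouched.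

Step 4
Reactants: 5 7-bromohept-1-ene; 6 (S)-2-(2-bromoethyl)oxirane
Product: 8 (R)-1-bromoundec-10-en-3-ol, via hept-6-en-1-ylmagnesium bromide 7 (not isolated)
Conditions: Mg, THF, rt; then 6 (0.75 equiv), CuI (copper iodide, 10 mol%), THF, −40 → −20 °C; aq. NH4Cl
Reagents that add atoms: none
Why: Copper-catalysed Grignard opening of a terminal epoxide at its CH2 carbon (SN2) is faster at −40 °C than coupling at the primary bromide, and the stereocentre is carried unchanged from 6, the descriptor changing from (S) to (R) only through the CIP ranks.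

Step 5
Reactants: 8 (R)-1-bromoundec-10-en-3-ol
Product: 9 (R)-[(1-bromoundec-10-en-3-yl)oxy](tert-butyl)dimethylsilane
Conditions: TBSOTf, 2,6-lutidine, CH2Cl2, −78 → 0 °C
Reagents that add atoms: tert-butyldimethylsilyl trifluoromethanesulfonate, CC(C)(C)[Si](C)(C)OS(=O)(=O)C(F)(F)F
Why: Silyl ether protection with a silyl triflate and a hindered base masks the secondary alcohol and does not touch the primary bromide or the alkene.

Step 6
Reactants: 9 (R)-[(1-bromoundec-10-en-3-yl)oxy](tert-butyl)dimethylsilane
Product: 11 (R)-10-bromo-8-(tert-butyldimethylsilyloxy)decanal, via secondary ozonide 10 (not isolated)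
Conditions: O3, CH2Cl2, −78 °C; then PPh3, −78 °C → rt
Reagents that add atoms: ozone, O=[O+][O-]
Why: Ozonolysis with reductive work-up (Criegee mechanism) cleaves the only alkene to the aldehyde, while the bromide, the silyl ether and the remote stereocentre are inert.

Step 7
Reactants: 12 (R)-γ-valerolactone
Product: 14 (5R)-5-methyl-4,5-dihydrofuran-2-yl diphenyl phosphate, via potassium lactone enolate 13 (not isolated)
Conditions: KHMDS (1.2 equiv) added to 12 + (PhO)2P(O)Cl (1.2 equiv), THF/HMPA, −78 °C; Et3N-buffered work-up, used within a day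
Reagents that add atoms: diphenyl chlorophosphate, O=P(Cl)(Oc1ccccc1)Oc1ccccc1
Why: Kinetic enolization and O-phosphorylation (enol phosphate formation with in situ trapping, which suppresses Claisen self-condensation) give the cyclic ketene acetal phosphate as the coupling electrophile, and the C5 stereocentre is not involved.

Step 8
Reactants: 4 2,4-dimethoxybenzoic acid; 11 (R)-10-bromo-8-(tert-butyldimethylsilyloxy)decanal
Product: 16 (3R)-3-[(7R)-9-bromo-7-(tert-butyldimethylsilyloxy)nonyl]-5,7-dimethoxy-2-benzofuran-1(3H)-one, via hydroxy acid 15 (not isolated)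
Conditions: Rh(Cpx)(C2H4)2 (5 mol%; Cpx = cyclopentadienyl fused through two CH2 groups to C2 and C2' of a 3,3'-dimethoxy-1,1'-binaphthyl; monovalent rhodium precatalyst), (PhCO2)2 (5 mol%, oxidises it in the flask to the trivalent rhodium dibenzoate), NaOPiv (20 mol%), 4 Å MS, ClCH2CH2Cl, 60 °C; 4 (1.5 equiv), 11 added slowly
Reagents that add atoms: none
Why: Proposed new method: carboxylate-assisted concerted metalation–deprotonation at C6, the only free ortho C–H of 4, gives a five-membered aryl–rhodium carboxylate on trivalent rhodium bearing the chiral cyclopentadienyl ligand, the aldehyde of 11 binds and inserts into the Rh–aryl bond through its Si face (the other face is blocked by the binaphthyl wall) to set the (R) benzylic centre, and protonolysis to hydroxy acid 15 with spontaneous five-ring lactonization pulls the adduct out of the otherwise unfavourable addition equilibrium and so keeps the kinetic ee; the closest known reaction type is the pentamethylcyclopentadienyl-rhodium-catalysed ortho C–H addition of benzoic acids or benzimidates to aldehydes with in situ lactonization to racemic phthalides, which has not been shown under chiral cyclopentadienyl control for a free benzoic acid and an unactivated, enolizable aliphatic aldehyde.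

Step 9
Reactants: 16 (3R)-3-[(7R)-9-bromo-7-(tert-butyldimethylsilyloxy)nonyl]-5,7-dimethoxy-2-benzofuran-1(3H)-one; 14 (5R)-5-methyl-4,5-dihydrofuran-2-yl diphenyl phosphate
Product: 18 (3R)-3-{(7R)-7-(tert-butyldimethylsilyloxy)-9-[(5R)-5-methyl-4,5-dihydrofuran-2-yl]nonyl}-5,7-dimethoxy-2-benzofuran-1(3H)-one, via alkylzinc bromide 17 (not isolated)
Conditions: Zn dust (3 equiv), LiCl (1.5 equiv), THF, 50 °C; then 14 (1.4 equiv), Pd(OAc)2 (5 mol%), SPhos (10 mol%), THF, 25 → 40 °C; aq. NaHCO3 work-up, Et3N-deactivated SiO2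
Reagents that add atoms: none
Why: LiCl-promoted zinc insertion into the primary C–Br bond followed by Negishi coupling, in which zerovalent palladium adds to the C–O bond of the ketene acetal phosphate and transmetalation and reductive elimination form the C(sp3)–C(sp2) bond at the future spiro carbon; the lactone, the silyl ether and all three stereocentres are untouched under these neutral conditions.

Step 10
Reactants: 18 (3R)-3-{(7R)-7-(tert-butyldimethylsilyloxy)-9-[(5R)-5-methyl-4,5-dihydrofuran-2-yl]nonyl}-5,7-dimethoxy-2-benzofuran-1(3H)-one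
Product: 19 (3R)-3-{(7R)-7-hydroxy-9-[(5R)-5-methyl-4,5-dihydrofuran-2-yl]nonyl}-5,7-dimethoxy-2-benzofuran-1(3H)-one
Conditions: TBAF (1.5 equiv), THF, 0 °C → rt; aq. NaHCO3 work-up, Et3N-deactivated SiO2
Reagents that add atoms: none
Why: Fluoride-mediated desilylation runs under basic conditions, which keep the acid-labile enol ether and the phthalide intact and do not touch any stereocentre.

Step 11
Reactants: 19 (3R)-3-{(7R)-7-hydroxy-9-[(5R)-5-methyl-4,5-dihydrofuran-2-yl]nonyl}-5,7-dimethoxy-2-benzofuran-1(3H)-one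
Product: 20 (3R)-5,7-dimethoxy-3-{6-[(2R,5S,7R)-7-methyl-1,6-dioxaspiro[4.4]nonan-2-yl]hexyl}-2-benzofuran-1(3H)-one
Conditions: confined chiral imidodiphosphoric acid built from two 3,3'-bis(2,4,6-triethylphenyl)-BINOL units (5 mol%), 4 Å MS, MTBE, −35 °C; then Et3N
Reagents that add atoms: none
Why: Kinetically controlled asymmetric Brønsted acid catalysed spiroacetalization of a hydroxy enol ether, in which protonation gives a cyclic oxocarbenium ion held in the chiral anion pocket and the side-chain hydroxyl closes on the face anti to the ring methyl group to give the (S) spiro centre (each alkyl group anti to the oxygen of the other ring), which does not re-ionize at −35 °C before the Et3N quench.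

## Compound list

1 | resorcinol (benzene-1,3-diol) | Oc1cccc(O)c1 | starting material
2 | 2,4-dihydroxybenzoic acid | OC(=O)c1ccc(O)cc1O | intermediate
3 | methyl 2,4-dimethoxybenzoate | COC(=O)c1ccc(OC)cc1OC | intermediate
4 | 2,4-dimethoxybenzoic acid | COc1ccc(C(=O)O)c(OC)c1 | intermediate
5 | 7-bromohept-1-ene | BrCCCCCC=C | starting material
6 | (S)-2-(2-bromoethyl)oxirane | BrCC[C@H]1CO1 | starting material
7 | hept-6-en-1-ylmagnesium bromide | C=CCCCCC[Mg]Br | intermediate
8 | (R)-1-bromoundec-10-en-3-ol | C=CCCCCCC[C@@H](O)CCBr | intermediate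
9 | (R)-[(1-bromoundec-10-en-3-yl)oxy](tert-butyl)dimethylsilane | C=CCCCCCC[C@@H](O[Si](C)(C)C(C)(C)C)CCBr | intermediate
10 | 3-[(7R)-9-bromo-7-(tert-butyldimethylsilyloxy)nonyl]-1,2,4-trioxolane (secondary ozonide, both epimers at the ring carbon) | O1OC(CCCCCC[C@@H](O[Si](C)(C)C(C)(C)C)CCBr)OC1 | intermediate
11 | (R)-10-bromo-8-(tert-butyldimethylsilyloxy)decanal | O=CCCCCCC[C@@H](O[Si](C)(C)C(C)(C)C)CCBr | intermediate
12 | (R)-γ-valerolactone [(5R)-5-methyloxolan-2-one] | C[C@@H]1CCC(=O)O1 | starting material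
13 | potassium (5R)-5-methyl-4,5-dihydrofuran-2-olate | C[C@@H]1CC=C([O-])O1.[K+] | intermediate
14 | (5R)-5-methyl-4,5-dihydrofuran-2-yl diphenyl phosphate | C[C@@H]1CC=C(OP(=O)(Oc2ccccc2)Oc2ccccc2)O1 | intermediate
15 | 2-[(1R,8R)-10-bromo-8-(tert-butyldimethylsilyloxy)-1-hydroxydecyl]-4,6-dimethoxybenzoic acid | COc1cc(OC)c(C(=O)O)c(c1)[C@H](O)CCCCCC[C@@H](O[Si](C)(C)C(C)(C)C)CCBr | intermediate
16 | (3R)-3-[(7R)-9-bromo-7-(tert-butyldimethylsilyloxy)nonyl]-5,7-dimethoxy-2-benzofuran-1(3H)-one | COc1cc(OC)c2c(c1)[C@@H](CCCCCC[C@@H](O[Si](C)(C)C(C)(C)C)CCBr)OC2=O | intermediate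
17 | alkylzinc bromide of 16 (terminal CH2Br replaced by CH2ZnBr; 3R and 7R unchanged) | COc1cc(OC)c2c(c1)[C@@H](CCCCCC[C@@H](O[Si](C)(C)C(C)(C)C)CC[Zn]Br)OC2=O | intermediate
18 | (3R)-3-{(7R)-7-(tert-butyldimethylsilyloxy)-9-[(5R)-5-methyl-4,5-dihydrofuran-2-yl]nonyl}-5,7-dimethoxy-2-benzofuran-1(3H)-one | COc1cc(OC)c2c(c1)[C@@H](CCCCCC[C@@H](O[Si](C)(C)C(C)(C)C)CCC1=CC[C@@H](C)O1)OC2=O | intermediate
19 | (3R)-3-{(7R)-7-hydroxy-9-[(5R)-5-methyl-4,5-dihydrofuran-2-yl]nonyl}-5,7-dimethoxy-2-benzofuran-1(3H)-one | COc1cc(OC)c2c(c1)[C@@H](CCCCCC[C@@H](O)CCC1=CC[C@@H](C)O1)OC2=O | intermediate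
20 | (3R)-5,7-dimethoxy-3-{6-[(2R,5S,7R)-7-methyl-1,6-dioxaspiro[4.4]nonan-2-yl]hexyl}-2-benzofuran-1(3H)-one | COc1cc(OC)c2c(c1)[C@@H](CCCCCC[C@@H]1CC[C@]3(CC[C@@H](C)O3)O1)OC2=O | target

## Step count and risks

Total step count: 11. Longest linear sequence: 7 steps (4, 5, 6, 8, 9, 10, 11; the arene branch 1, 2, 3, 8, 9, 10, 11 is equally long).

The three steps most likely to fail:

**Step 8 (the proposed new C–H addition and lactonization).** Insertion of an unactivated aldehyde may be slow, aldol self-condensation of 11 may compete, and the ee is untested. The fallback uses known chemistry only; it sets out from resorcinol 1 and aldehyde 11 and comes back to the route at 16. Resorcinol 1 is O-methylated (Me2SO4, K2CO3, acetone, reflux) to 1,3-dimethoxybenzene F1. Sterically governed C–H borylation ([Ir(OMe)(cod)]2, 4,4'-di-tert-butyl-2,2'-bipyridine, B2pin2, THF, 80 °C) gives 2-(3,5-dimethoxyphenyl)-4,4,5,5-tetramethyl-1,3,2-dioxaborolane F2. Rhodium-catalysed 1,2-addition of F2 to 11 ([Rh(OH)(cod)]2, P(t-Bu)3, dioxane/H2O, 40 °C) gives (8R)-10-bromo-8-(tert-butyldimethylsilyloxy)-1-(3,5-dimethoxyphenyl)decan-1-ol F3 as both C1 epimers. Dess–Martin oxidation gives (R)-10-bromo-8-(tert-butyldimethylsilyloxy)-1-(3,5-dimethoxyphenyl)decan-1-one F4. Reduction with (S)-Me-CBS oxazaborolidine and BH3·SMe2 (THF, −20 °C; aryl large, n-alkyl small) gives (1R,8R)-10-bromo-8-(tert-butyldimethylsilyloxy)-1-(3,5-dimethoxyphenyl)decan-1-ol F5. NBS (CH2Cl2, −20 → 0 °C) brominates the ring position between the carbinol carbon and a methoxy group to give (1R,8R)-10-bromo-1-(2-bromo-3,5-dimethoxyphenyl)-8-(tert-butyldimethylsilyloxy)decan-1-ol F6. Carbonylative lactonization (Pd(OAc)2, Xantphos, CO 1 atm, K2CO3, toluene, 90 °C; zerovalent palladium inserts into the aryl C–Br bond) closes the phthalide and gives 16.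

**Step 9 (Negishi coupling with a five-ring ketene acetal phosphate).** The phosphate 14 is hydrolytically fragile, and the alkylzinc may give β-hydride elimination or protodemetalation. The fallback sets out from 16 and comes back at 18. Alkyl Sonogashira coupling of bromide 16 with bought (R)-pent-4-yn-2-ol ([Pd(C3H5)Cl]2, 1,3-bis(1-adamantyl)imidazolium chloride, CuI, Cs2CO3, DMF/Et2O, 45 °C) gives (3R)-3-[(7R,13R)-7-(tert-butyldimethylsilyloxy)-13-hydroxytetradec-10-yn-1-yl]-5,7-dimethoxy-2-benzofuran-1(3H)-one F7. Base-buffered 5-endo-dig hydroalkoxylation with monovalent gold (Au(PPh3)(NTf2) 2 mol%, 2,6-di-tert-butylpyridine, CH2Cl2, 0 °C) closes the homopropargylic alcohol onto the distal alkyne carbon and gives the dihydrofuran 18.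

**Step 11 (catalyst control of a [4.4] spiro centre that has no thermodynamic bias).** The long side chain may not fit the confined acid, and any adventitious acid erodes the ratio. The fallback sets out from 19 and comes back at 20. Camphorsulfonic acid (5 mol%, CH2Cl2, rt) closes 19 under thermodynamic control to a roughly 1:1 mixture of 20 and its spiro epimer (3R)-5,7-dimethoxy-3-{6-[(2R,5R,7R)-7-methyl-1,6-dioxaspiro[4.4]nonan-2-yl]hexyl}-2-benzofuran-1(3H)-one F8. The two are separated by preparative HPLC, and F8 is put back into the same acid to regenerate the mixture, so material converges on 20 over a few cycles.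

## Further compounds

F1 | step 8 | 1,3-dimethoxybenzene | COc1cccc(OC)c1
F2 | step 8 | 2-(3,5-dimethoxyphenyl)-4,4,5,5-tetramethyl-1,3,2-dioxaborolane | COc1cc(OC)cc(c1)B1OC(C)(C)C(C)(C)O1
F3 | step 8 | (8R)-10-bromo-8-(tert-butyldimethylsilyloxy)-1-(3,5-dimethoxyphenyl)decan-1-ol (both C1 epimers) | COc1cc(OC)cc(c1)C(O)CCCCCC[C@@H](O[Si](C)(C)C(C)(C)C)CCBr
F4 | step 8 | (R)-10-bromo-8-(tert-butyldimethylsilyloxy)-1-(3,5-dimethoxyphenyl)decan-1-one | COc1cc(OC)cc(c1)C(=O)CCCCCC[C@@H](O[Si](C)(C)C(C)(C)C)CCBr
F5 | step 8 | (1R,8R)-10-bromo-8-(tert-butyldimethylsilyloxy)-1-(3,5-dimethoxyphenyl)decan-1-ol | COc1cc(OC)cc(c1)[C@H](O)CCCCCC[C@@H](O[Si](C)(C)C(C)(C)C)CCBr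
F6 | step 8 | (1R,8R)-10-bromo-1-(2-bromo-3,5-dimethoxyphenyl)-8-(tert-butyldimethylsilyloxy)decan-1-ol | COc1cc(OC)c(Br)c(c1)[C@H](O)CCCCCC[C@@H](O[Si](C)(C)C(C)(C)C)CCBr
F7 | step 9 | (3R)-3-[(7R,13R)-7-(tert-butyldimethylsilyloxy)-13-hydroxytetradec-10-yn-1-yl]-5,7-dimethoxy-2-benzofuran-1(3H)-one | COc1cc(OC)c2c(c1)[C@@H](CCCCCC[C@@H](O[Si](C)(C)C(C)(C)C)CCC#CC[C@@H](C)O)OC2=O
F8 | step 11 | (3R)-5,7-dimethoxy-3-{6-[(2R,5R,7R)-7-methyl-1,6-dioxaspiro[4.4]nonan-2-yl]hexyl}-2-benzofuran-1(3H)-one | COc1cc(OC)c2c(c1)[C@@H](CCCCCC[C@@H]1CC[C@@]3(CC[C@@H](C)O3)O1)OC2=O
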